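I followed one unit of X to the end of the flask. It could join a chain as D, fall into the gap that D + X leaves below the charge, or stay X. So the average length is the fraction of the charge found in D, times a ceiling. With one chain per E, the ceiling length, the units per chain if each unit of X joined a chain, is 100 for birch and 400 for larch.

| setting | spring | autumn | noon | birch | larch |
|---|---|---|---|---|---|
| X | 1 M | 1 M | 1 M | 1.0 M | 1.0 M |
| L | 0.30 M | 0.30 M | 0.30 M | 0.300 M | 0.300 M |
| E | 0.2 mol% | 0.52 mol% | 0.71 mol% | 1 mol% | 0.25 mol% |
| remark | run made earlier | run made earlier | run made earlier |  |  |
| time |  |  |  | 8.0 min | 8.0 min |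

- spring (time / min: D / %, X / %): 0.417: 5.5, 91.5; 0.833: 8.4, 82.2; 1.50: 14.7, 68.1; 3.00: 30.9, 48.3; 6.00: 48.4, 26.4
- autumn (time / min: D / %, X / %): 0.417: 9.0, 84.9; 0.833: 21.4, 67.0; 1.50: 39.6, 48.5; 3.00: 59.9, 23.9; 6.00: 76.8, 6.1
- noon (time / min: D / %, X / %): 0.500: 18.3, 77.2; 1.33: 43.4, 45.9; 2.50: 65.6, 21.4; 4.00: 77.8, 8.2; 6.00: 82.3, 3.5

(scatter of a reading: 1 percentage point)

- the average divides the monomer in chains by the number of chains begun, living and dead together
- the earlier runs do not show the number of chains; that part of a forecast is a guess

* which of the two ends with the longer chains by the average number of monomer units in a chain (chains begun, living or dead) ("neither" if they lie within 10%) (birch / larch / neither)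
* average number of monomer units in a chain (chains begun, living or dead) at the end, birch
* average number of monomer units in a chain (chains begun, living or dead) at the end, larch

I asked what could be off. Chains per E passes whole into the length, and the runs do not show it, so I assumed it. Time weighed little for birch: noon, with less E, had 3.5% of X left at 6.00 min. For larch it weighed more: spring, with less E, still had 26.4% of X at 6.00 min. The gap also passes into the length, and it widened as E fell: 25.2% in spring, 14.2% at noon, both read at 6.00 min.

So I gave birch noon's gap and neglected its remaining X, which made my estimate of its length 85.8. Larch's loading times time exceeded noon's at 2.50 min, so I put its X below noon's reading of 21.4%. With spring's gap, I reckoned a floor of 214 for its length.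

The forecast said larch, with 88 for birch and 245 for larch, on “living-like chains, with little termination and one chain per E”. Its birch stood near mine, and its larch above my floor.

The flasks gave 86.2 for birch and 248 for larch, so larch ended longer.

    X + Q → D + Q, rate k1*[Q]*[X] (k = 1.30 M⁻¹ s⁻¹)
    X + E → Q + D (k = 0.110 M⁻¹ s⁻¹)
    L + X → Z (k = 0.00820 M⁻¹ s⁻¹)

Larch's ceiling, taken with its D of 62.1%, makes 248, and birch's ceiling, taken with its D of 86.2%, makes 86.2. The difference in loading of E is the main reason for the gap between them: larch given birch's loading ended at 86.2. A further flask like larch, with 0.062 mol% of E, had a ceiling of 1610 and D of 24.7%, which makes 399, and it ended at 399.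

(The earlier runs and the new flask were computed for substances that don't exist.)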